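**Plan**

1. Retrosynthesis: the eight benzyl ethers and the C3 acetate come off last. Ring C of the upper (epiafzelechin) unit is then cut at C4–C4a and C2–C3 together, giving an O-aryl oxocarbenium ion (O1 of ring A already bonded to C2) and an (E)-enol acetate whose two alkene carbons become C3 and C4 and which already carries the complete catechin unit on C4.
2. Enabling feature: O1–C8a=C4a of the phloroglucinol ring A together with the benzylic C2 form a cationic 2-oxa-diene. C4 is bonded to C8 of the catechin ring A, a 2,4,6-trioxygenated aryl that makes C3 the nucleophilic alkene carbon and stabilises the charge at C4 for the Friedel–Crafts closure onto C4a.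
3. Forward: (+)-catechin is perbenzylated, brominated at C8, formylated, and converted via the (E)-alkenylboronate into the (E)-enol acetate (7 steps). In parallel, 4-(benzyloxy)benzaldehyde and 3,5-bis(benzyloxy)phenol give a mixed O-aryl O-methyl acetal (2 steps). The two are joined with closure of ring C in one operation, followed by deacetylation and hydrogenolysis.
4. Stereochemistry: the lower unit (2R,3S) is carried unchanged from (+)-catechin. 3,4-trans comes from the (E)-alkene and acetoxy participation. 2,4-trans (hence 2,3-cis) comes from exo, pseudoaxial placement of the catechin ring away from the peri 5-benzyloxy group. The absolute sense (2R,3R,4R) comes from a chiral Brønsted acid counter-anion.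

Key step: step 10

Remark: the direction of induction by the chiral acid in step 10 cannot be predicted with confidence; the enantiomer that favours the (2R,3R,4R) upper unit is meant.

**Route**

Step 1
Reactants: 1 (+)-catechin
Product: 2 5,7,3',4'-tetra-O-benzyl-(+)-catechin
Conditions: BnBr (4.4 equiv), K2CO3 (5 equiv), DMF, 0 °C → rt, N2
Reagents that add atoms: benzyl bromide, BrCc1ccccc1
Why: Williamson etherification with a carbonate base alkylates only the four phenols and is too mild to open ring C, so C2 and C3 should keep their configuration.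

Step 2
Reactants: 2 5,7,3',4'-tetra-O-benzyl-(+)-catechin
Product: 3 3,5,7,3',4'-penta-O-benzyl-(+)-catechin
Conditions: NaH (1.5 equiv), BnBr (1.3 equiv), n-Bu4NI (5 mol %), DMF, 0 °C → rt
Reagents that add atoms: benzyl bromide, BrCc1ccccc1
Why: Williamson benzylation of the secondary alkoxide is safe once every phenol is capped, because no quinone methide can form and C2 cannot epimerise.

Step 3
Reactants: 3 3,5,7,3',4'-penta-O-benzyl-(+)-catechin
Product: 4 8-bromo-3,5,7,3',4'-penta-O-benzylcatechin
Conditions: NBS (1.05 equiv), CH2Cl2, −78 °C → rt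
Reagents that add atoms: N-bromosuccinimide, O=C1CCC(=O)N1Br
Why: Electrophilic aromatic bromination of 5,7-di-O-benzyl flavan-3-ol ethers is known to occur at C8 in preference to C6.

Step 4
Reactants: 4 8-bromo-3,5,7,3',4'-penta-O-benzylcatechin
Product: 6 8-formyl-3,5,7,3',4'-penta-O-benzylcatechin, via 8-lithio arene 5 (not isolated)
Conditions: n-BuLi (1.1 equiv), THF, −78 °C; then DMF, −78 → 0 °C; H2O
Reagents that add atoms: N,N-dimethylformamide, CN(C)C=O
Why: Bromine–lithium exchange at −78 °C is faster than benzylic deprotonation, and the aryllithium is formylated by DMF (Bouveault formylation).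

Step 5
Reactants: 6 8-formyl-3,5,7,3',4'-penta-O-benzylcatechin
Product: 7 (E)-2-(3,5,7,3',4'-penta-O-benzylcatechin-8-yl)vinylboronic acid pinacol ester
Conditions: CH2(Bpin)2 (1.3 equiv), LiTMP (from 2,2,6,6-tetramethylpiperidine and n-BuLi, 1.3 equiv), THF, 0 °C; then 6, −78 °C → rt; H2O
Reagents that add atoms: bis[(pinacolato)boryl]methane, CC1(C)OB(CB2OC(C)(C)C(C)(C)O2)OC1(C)C
Why: Boron-Wittig olefination, in which the lithiated geminal bis(boronate) adds to the aldehyde and syn-eliminates a B–O unit, should give the trans-1,2-disubstituted alkenylboronate selectively.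

Step 6
Reactants: 7 (E)-2-(3,5,7,3',4'-penta-O-benzylcatechin-8-yl)vinylboronic acid pinacol ester
Product: 8 potassium (E)-[2-(3,5,7,3',4'-penta-O-benzylcatechin-8-yl)vinyl]trifluoroborate
Conditions: KHF2 (4.5 M aq, 4 equiv), MeOH, rt; extraction into acetone, precipitation with Et2O
Reagents that add atoms: potassium hydrogen difluoride, [K+].F[H-]F
Why: Pinacol boronates are converted by aqueous KHF2 into potassium trifluoroborates without change of alkene geometry.

Step 7
Reactants: 8 potassium (E)-[2-(3,5,7,3',4'-penta-O-benzylcatechin-8-yl)vinyl]trifluoroborate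
Product: 9 (E)-2-(3,5,7,3',4'-penta-O-benzylcatechin-8-yl)vinyl acetate
Conditions: AcOH (3 equiv), CuBr (10 mol %), DMAP (20 mol %), 4 Å MS, O2 (1 atm), CH2Cl2, 40 °C
Reagents that add atoms: acetic acid, CC(=O)O
Why: Copper-catalysed oxidative C–O coupling (Chan–Lam type) of alkenyltrifluoroborates with carboxylic acids gives enol esters with retention of alkene geometry.

Step 8
Reactants: 10 4-(benzyloxy)benzaldehyde
Product: 11 4-(benzyloxy)benzaldehyde dimethyl acetal
Conditions: HC(OMe)3 (neat), p-TsOH·H2O (1 mol %), rt; Et3N quench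
Reagents that add atoms: trimethyl orthoformate, COC(OC)OC
Why: Acid-catalysed acetalisation, driven by the orthoester as water scavenger.

Step 9
Reactants: 11 4-(benzyloxy)benzaldehyde dimethyl acetal, 12 3,5-bis(benzyloxy)phenol
Product: 14 1-{[3,5-bis(benzyloxy)phenoxy](methoxy)methyl}-4-(benzyloxy)benzene (racemic mixed acetal), via alpha-chloro ether 13 (not isolated)
Conditions: AcCl (1.2 equiv), SOCl2 (2 mol %), CH2Cl2, 0 °C → rt, evaporation; then 12, i-Pr2NEt (1.5 equiv), CH2Cl2, −40 → 0 °C; chromatography on Et3N-deactivated silica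
Reagents that add atoms: none
Why: Acetyl chloride turns the dimethyl acetal into the alpha-chloro ether, which O-alkylates the phenol under amine base as chloromethyl methyl ether does in a MOM protection; the racemic acetal carbon is planarised in step 10.

Step 10
Reactants: 14 1-{[3,5-bis(benzyloxy)phenoxy](methoxy)methyl}-4-(benzyloxy)benzene, 9 (E)-2-(3,5,7,3',4'-penta-O-benzylcatechin-8-yl)vinyl acetate
Product: 17 3-O-acetyl-5,7,4'-tri-O-benzylepiafzelechin-(4β→8)-3,5,7,3',4'-penta-O-benzylcatechin, via oxocarbenium ion 15 (not isolated), via acetoxonium ion 16 (not isolated)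
Conditions: 3,3'-bis(2,4,6-triisopropylphenyl)-1,1'-binaphthalene-2,2'-diyl N-triflylphosphoramide (C51H57F3NO5PS, 10 mol %) of the required handedness, 5 Å MS, toluene/CH2Cl2, −60 → −30 °C, slow addition of 14 (1.5 equiv) to 9; Et3N quench
Reagents that add atoms: none
Why: Proposed new method: the chiral acid protonates the methoxy group of 14, methanol is lost, and the (E)-O-aryl oxocarbenium ion 15 (the cationic 2-oxa-diene C2=O1–C8a=C4a) is held in a contact ion pair with the chiral anion; enol acetate 9 attacks C2 through its acetoxy-bearing carbon (the future C3) because the 2,4,6-trioxygenated catechin ring, not the weakly donating acetoxy group, stabilises the charge developing at C4, this cation is bridged by the acetate carbonyl as the trans-dioxolanylium ion 16, and the ortho carbon C4a of ring A then attacks C4 anti to the bridging oxygen and returns a proton to the catalyst. The closest known reaction type is the oxa-Povarov reaction (Lewis-acid-promoted formal inverse-electron-demand [4+2] cycloaddition of aryl oxocarbenium ions from phenol-derived mixed acetals with styrenes), together with chiral-acid-catalysed Povarov reactions and additions to oxocarbenium ions; new here are the enol ester as 2π partner and face control by a chiral counter-anion. Ring C is the only ring closed: after the intermolecular C2–C3 bond, the C4–C4a bond forms by intramolecular Friedel–Crafts alkylation that is 6-exo-tet at C4 of 16 and 6-endo with respect to the C4a=C8a bond, so the whole event is a stepwise formal [4+2] cycloaddition. C3 and C4 are set trans by the (E)-alkene and, should the cation rotate, by the anti opening of 16; C2 relative to them is set because the 4-(benzyloxy)phenyl group sits in the outside (later equatorial) position of the (E)-oxocarbenium ion while the bulky 2,6-disubstituted catechin ring should take the exo (later pseudoaxial) position at C4 to avoid the peri 5-benzyloxy group of ring A, leaving the acetoxy group endo (later axial) where it can bridge C4, which gives 2,3-cis-2,4-trans; the chiral anion shields one face of 15 and so should fix C2 as R, from which C3 (R) and C4 (R) follow. The step needs regioselectivity in the first bond (secured by the trioxygenated aryl on C4), a single closure site (the two ortho carbons of the 3,5-bis(benzyloxy)phenoxy ring are equivalent, so only the 5,7-dioxygenated ring A can form), endo/exo and facial selectivity (peri strain, acetoxy bridging and the chiral anion; the (+)-catechin unit is too remote to direct but makes any wrong-face adduct a separable diastereomer), and chemoselectivity for the alkene over arene C–H positions (slow addition of 14 at low temperature).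

Step 11
Reactants: 17 3-O-acetyl-5,7,4'-tri-O-benzylepiafzelechin-(4β→8)-3,5,7,3',4'-penta-O-benzylcatechin
Product: 18 5,7,4'-tri-O-benzylepiafzelechin-(4β→8)-3,5,7,3',4'-penta-O-benzylcatechin
Conditions: K2CO3 (0.5 equiv), MeOH/THF 1:1, rt
Reagents that add atoms: none
Why: Base-catalysed transesterification removes the secondary acetate while benzyl ethers, the interflavan bond and all stereocentres (no free phenol, so no ring opening) are unaffected.

Step 12
Reactants: 18 5,7,4'-tri-O-benzylepiafzelechin-(4β→8)-3,5,7,3',4'-penta-O-benzylcatechin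
Product: 19 epiafzelechin-(4β→8)-catechin (target, gambiriin C as drawn)
Conditions: H2 (1 atm), Pd(OH)2/C, THF/MeOH/H2O, rt; filtration, lyophilisation
Reagents that add atoms: none
Why: Neutral hydrogenolysis cleaves all eight benzyl ethers, as in established procyanidin syntheses, and should leave the acid-labile C4–C8 bond and both benzylic C2–O1 bonds intact.

**Compound list**

1 | (+)-catechin, (2R,3S)-2-(3,4-dihydroxyphenyl)chromane-3,5,7-triol | Oc1cc(O)c2c(c1)O[C@H](c1ccc(O)c(O)c1)[C@@H](O)C2 | starting material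
2 | 5,7,3',4'-tetra-O-benzyl-(+)-catechin (2R,3S) | c1ccccc1COc1cc(OCc3ccccc3)c2c(c1)O[C@H](c1ccc(OCc3ccccc3)c(OCc3ccccc3)c1)[C@@H](O)C2 | intermediate
3 | 3,5,7,3',4'-penta-O-benzyl-(+)-catechin (2R,3S) | c1ccccc1COc1cc(OCc3ccccc3)c2c(c1)O[C@H](c1ccc(OCc3ccccc3)c(OCc3ccccc3)c1)[C@@H](OCc1ccccc1)C2 | intermediate
4 | 8-bromo-3,5,7,3',4'-penta-O-benzylcatechin (2R,3S) | Brc1c(OCc3ccccc3)cc(OCc3ccccc3)c2c1O[C@H](c1ccc(OCc3ccccc3)c(OCc3ccccc3)c1)[C@@H](OCc1ccccc1)C2 | intermediate
5 | 8-lithio-3,5,7,3',4'-penta-O-benzylcatechin (2R,3S), not isolated | [Li]c1c(OCc3ccccc3)cc(OCc3ccccc3)c2c1O[C@H](c1ccc(OCc3ccccc3)c(OCc3ccccc3)c1)[C@@H](OCc1ccccc1)C2 | intermediate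
6 | 8-formyl-3,5,7,3',4'-penta-O-benzylcatechin (2R,3S) | O=Cc1c(OCc3ccccc3)cc(OCc3ccccc3)c2c1O[C@H](c1ccc(OCc3ccccc3)c(OCc3ccccc3)c1)[C@@H](OCc1ccccc1)C2 | intermediate
7 | (E)-2-(3,5,7,3',4'-penta-O-benzylcatechin-8-yl)vinylboronic acid pinacol ester | CC1(C)OB(/C=C/c2c(OCc3ccccc3)cc(OCc3ccccc3)c3c2O[C@H](c2ccc(OCc4ccccc4)c(OCc4ccccc4)c2)[C@@H](OCc2ccccc2)C3)OC1(C)C | intermediate
8 | potassium (E)-[2-(3,5,7,3',4'-penta-O-benzylcatechin-8-yl)vinyl]trifluoroborate | F[B-](F)(F)/C=C/c1c(OCc3ccccc3)cc(OCc3ccccc3)c2c1O[C@H](c1ccc(OCc3ccccc3)c(OCc3ccccc3)c1)[C@@H](OCc1ccccc1)C2.[K+] | intermediate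
9 | (E)-2-(3,5,7,3',4'-penta-O-benzylcatechin-8-yl)vinyl acetate | CC(=O)O/C=C/c1c(OCc3ccccc3)cc(OCc3ccccc3)c2c1O[C@H](c1ccc(OCc3ccccc3)c(OCc3ccccc3)c1)[C@@H](OCc1ccccc1)C2 | intermediate
10 | 4-(benzyloxy)benzaldehyde | O=Cc1ccc(OCc2ccccc2)cc1 | starting material
11 | 4-(benzyloxy)benzaldehyde dimethyl acetal | COC(OC)c1ccc(OCc2ccccc2)cc1 | intermediate
12 | 3,5-bis(benzyloxy)phenol | Oc1cc(OCc2ccccc2)cc(OCc2ccccc2)c1 | starting material
13 | 1-(benzyloxy)-4-[chloro(methoxy)methyl]benzene (racemic), not isolated | COC(Cl)c1ccc(OCc2ccccc2)cc1 | intermediate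
14 | 1-{[3,5-bis(benzyloxy)phenoxy](methoxy)methyl}-4-(benzyloxy)benzene (racemic) | COC(Oc1cc(OCc2ccccc2)cc(OCc2ccccc2)c1)c1ccc(OCc2ccccc2)cc1 | intermediate
15 | (E)-[4-(benzyloxy)benzylidene][3,5-bis(benzyloxy)phenyl]oxonium ion (counter-ion: catalyst anion), not isolated | c1ccccc1COc1ccc(cc1)/C=[O+]/c1cc(OCc2ccccc2)cc(OCc2ccccc2)c1 | intermediate
16 | trans-4,5-disubstituted 2-methyl-1,3-dioxolan-2-ylium ion: one ring carbon (future C4) carries the penta-O-benzylcatechin-8-yl group, the other (future C3) the CH(aryloxy)(4-benzyloxyphenyl) group with C2 and C3 as in 17; not isolated | c1ccccc1COc1ccc(cc1)[C@H]([C@@H]1OC(C)=[O+][C@H]1c1c(OCc2ccccc2)cc(OCc2ccccc2)c2c1O[C@H](c1ccc(OCc3ccccc3)c(OCc3ccccc3)c1)[C@@H](OCc1ccccc1)C2)Oc1cc(OCc2ccccc2)cc(OCc2ccccc2)c1 | intermediate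
17 | 3-O-acetyl-5,7,4'-tri-O-benzylepiafzelechin-(4β→8)-3,5,7,3',4'-penta-O-benzylcatechin; upper unit (2R,3R,4R), lower unit (2R,3S) | c1ccccc1COc1ccc(cc1)[C@H]1Oc2cc(OCc3ccccc3)cc(OCc3ccccc3)c2[C@H](c2c(OCc3ccccc3)cc(OCc3ccccc3)c3c2O[C@H](c2ccc(OCc4ccccc4)c(OCc4ccccc4)c2)[C@@H](OCc2ccccc2)C3)[C@H]1OC(C)=O | intermediate
18 | 5,7,4'-tri-O-benzylepiafzelechin-(4β→8)-3,5,7,3',4'-penta-O-benzylcatechin; upper unit (2R,3R,4R), lower unit (2R,3S) | c1ccccc1COc1ccc(cc1)[C@H]1Oc2cc(OCc3ccccc3)cc(OCc3ccccc3)c2[C@H](c2c(OCc3ccccc3)cc(OCc3ccccc3)c3c2O[C@H](c2ccc(OCc4ccccc4)c(OCc4ccccc4)c2)[C@@H](OCc2ccccc2)C3)[C@H]1O | intermediate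
19 | epiafzelechin-(4β→8)-catechin (gambiriin C as drawn); upper unit (2R,3R,4R), lower unit (2R,3S) | Oc1ccc([C@H]2Oc3cc(O)cc(O)c3[C@H](c3c(O)cc(O)c4c3O[C@H](c3ccc(O)c(O)c3)[C@@H](O)C4)[C@H]2O)cc1 | target

**Totals and risks**

Total step count: 12. Longest linear sequence: 10 steps (steps 1 to 7, then 10, 11, 12).

Steps most likely to fail:

Step 10 (bears the label "Proposed new method:"). The first C–C bond may form with poor endo/exo or facial selectivity, closing ring C in the 2,3-trans-3,4-trans series or with the mirror-image upper unit. The oxocarbenium ion may also attack arene C–H positions of 9 or 14, and the acid may protonate the electron-rich styrene. The fallback uses known chemistry and makes the interflavan C4–C8 bond instead of ring C; it sets out from 3 and comes back at 17. Commercial (−)-epiafzelechin, (2R,3R)-2-(4-hydroxyphenyl)chromane-3,5,7-triol, would be benzylated at its three phenols (BnBr, K2CO3, DMF) to 5,7,4'-tri-O-benzylepiafzelechin F1. Oxidation at C4 with DDQ in the presence of 2-ethoxyethanol (CH2Cl2, rt) should give 4β-(2-ethoxyethoxy)-5,7,4'-tri-O-benzylepiafzelechin F2, and acetylation (Ac2O, pyridine, DMAP) its 3-O-acetate, 3-O-acetyl-4β-(2-ethoxyethoxy)-5,7,4'-tri-O-benzylepiafzelechin F3. Ionisation of F3 with catalytic TMSOTf in CH2Cl2 at −78 °C in the presence of an excess of 3 should give 17 by Friedel–Crafts attack of C8 of 3 on the C4 cation, anti to the participating 3-acetoxy group.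

Step 7. Protodeboronation of the electron-rich alkenyltrifluoroborate may outrun transmetalation to copper, and the styrene may degrade under the oxidative conditions. The fallback sets out from 7 and comes back at 9. Oxidation of the C–B bond (NaBO3·4H2O, THF/H2O, rt) would give 2-(3,5,7,3',4'-penta-O-benzylcatechin-8-yl)acetaldehyde F4. Enol acetylation (Ac2O, Et3N, DMAP, CH2Cl2) should give 9 together with its geometric isomer, (Z)-2-(3,5,7,3',4'-penta-O-benzylcatechin-8-yl)vinyl acetate F5. F5 would be removed by chromatography and recycled to F4 by methanolysis.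

Step 9. C-alkylation of the phloroglucinol-type ring may compete with O-alkylation through the oxocarbenium-like chloro ether, and the acid-labile mixed acetal may hydrolyse or disproportionate on isolation. The fallback sets out from 12 and comes back at 14. Williamson etherification of 12 with commercial 4-(benzyloxy)benzyl chloride (K2CO3, DMF) would give 1,3-bis(benzyloxy)-5-{[4-(benzyloxy)benzyl]oxy}benzene F6; the O–C2 bond is thus made by an SN2 reaction at the ether oxidation level. DDQ oxidation of its para-alkoxybenzylic C–H bond in the presence of methanol (CH2Cl2, 4 Å MS, 0 °C) should then give 14.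

Further compounds
F1 | step 10 | 5,7,4'-tri-O-benzylepiafzelechin (2R,3R) | c1ccccc1COc1ccc(cc1)[C@H]1Oc2cc(OCc3ccccc3)cc(OCc3ccccc3)c2C[C@H]1O
F2 | step 10 | 4β-(2-ethoxyethoxy)-5,7,4'-tri-O-benzylepiafzelechin | c1ccccc1COc1ccc(cc1)[C@H]1Oc2cc(OCc3ccccc3)cc(OCc3ccccc3)c2[C@H](OCCOCC)[C@H]1O
F3 | step 10 | 3-O-acetyl-4β-(2-ethoxyethoxy)-5,7,4'-tri-O-benzylepiafzelechin | c1ccccc1COc1ccc(cc1)[C@H]1Oc2cc(OCc3ccccc3)cc(OCc3ccccc3)c2[C@H](OCCOCC)[C@H]1OC(C)=O
F4 | step 7 | 2-(3,5,7,3',4'-penta-O-benzylcatechin-8-yl)acetaldehyde | O=CCc1c(OCc3ccccc3)cc(OCc3ccccc3)c2c1O[C@H](c1ccc(OCc3ccccc3)c(OCc3ccccc3)c1)[C@@H](OCc1ccccc1)C2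
F5 | step 7 | (Z)-2-(3,5,7,3',4'-penta-O-benzylcatechin-8-yl)vinyl acetate | CC(=O)O/C=C\c1c(OCc3ccccc3)cc(OCc3ccccc3)c2c1O[C@H](c1ccc(OCc3ccccc3)c(OCc3ccccc3)c1)[C@@H](OCc1ccccc1)C2
F6 | step 9 | 1,3-bis(benzyloxy)-5-{[4-(benzyloxy)benzyl]oxy}benzene | c1ccccc1COc1ccc(cc1)COc1cc(OCc2ccccc2)cc(OCc2ccccc2)c1
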